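## Retrosynthetic overview

1. Flavonol 9 ⇐ hemiketal 8 ⇐ open-chain 2-hydroxy-1,3-diketone 7: the pyranone ring C is the only ring built and is closed last (phenol adds to the ketone, then water is lost).
2. 7 ⇐ aldehyde 3 + glyoxal 5: the C3–C4 bond joins two formyl carbons. The A-ring aldehyde carbon reacts as an acyl anion (carbene-derived Breslow enaminol) with the aldehyde carbon of 4-methoxyphenylglyoxal (crossed benzoin).
3. 3 ⇐ 2,4,6-trihydroxybenzaldehyde 1 + prenyl bromide 2 (4-O-selective etherification). Rings A and B are purchased.

Assumption: the target has no stereocentre and no E/Z-isomeric double bond, so the SMILES is the full stereochemical description; 4-methoxyphenylglyoxal is bought as its stable monohydrate.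

## Route

Step 1
Reactants: 1 2,4,6-trihydroxybenzaldehyde; 2 prenyl bromide (1-bromo-3-methylbut-2-ene, 1.05 equiv)
Product: 3 2,6-dihydroxy-4-(3-methylbut-2-en-1-yloxy)benzaldehyde
Conditions: K2CO3 (1.0 equiv), acetone, rt → 45 °C, 12 h
Reagents that add atoms: prenyl bromide (compound 2), CC(C)=CCBr
Why: Williamson ether synthesis (SN2) in which the 4-OH, the most acidic phenol and the only one not held in an intramolecular hydrogen bond to the formyl group, is alkylated selectively with one equivalent of base and bromide; no stereocentre is formed.

Step 2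
Reactants: 3 2,6-dihydroxy-4-(3-methylbut-2-en-1-yloxy)benzaldehyde; 4 4-methoxyphenylglyoxal monohydrate (1.5 equiv)
Product: 9 3,5-dihydroxy-2-(4-methoxyphenyl)-7-(3-methylbut-2-en-1-yloxy)-4H-chromen-4-one (target), via 4-methoxyphenylglyoxal 5 (not isolated), via Breslow enaminol 6 (not isolated), via 2-hydroxy-1,3-diketone 7 (not isolated), via 2,3-dihydroxyflavanone 8 (not isolated)
Conditions: 3-benzyl-5-(2-hydroxyethyl)-4-methylthiazolium chloride (20 mol %), Et3N (40 mol %), 4 Å MS, THF, 50 °C, Ar, THF solution of 4 (pre-dried over 4 Å MS) added over 6 h; then AcOH, 60 °C, 2 h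
Reagents that add atoms: 4-methoxyphenylglyoxal monohydrate (compound 4), COc1ccc(cc1)C(=O)C(O)O
Why: Proposed new method: the thiazol-2-ylidene adds to the hydrogen-bond-activated formyl group of 3 (kept un-ionised by the weak amine base in THF) and proton transfer gives Breslow enaminol 6, an acyl anion equivalent whose carbon (future C4) attacks the far more electrophilic, non-enolisable aldehyde carbon of 5 (future C3) in a crossed benzoin reaction that releases the carbene and 7 (should 5 act as donor instead, the isomeric 3-hydroxy-1,2-diketone reaches 7 by enediol tautomerism); the ortho-phenol then closes onto the anisoyl ketone (6-exo-trig hemiketal 8) and acid-promoted loss of water gives the aromatic 4-pyranone irreversibly, which drains the reversible benzoin equilibria; the closest known reactions are carbene-catalysed chemoselective crossed benzoin couplings of electron-rich aldehydes with activated carbonyl acceptors and the acid cyclodehydration of 2'-hydroxydibenzoylmethanes to flavones; the transient sp3 centres of 7 and 8 are racemic and become sp2 in 9.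

## Compound list

1 | 2,4,6-trihydroxybenzaldehyde | O=Cc1c(O)cc(O)cc1O | starting material
2 | prenyl bromide (1-bromo-3-methylbut-2-ene) | CC(C)=CCBr | starting material
3 | 2,6-dihydroxy-4-(3-methylbut-2-en-1-yloxy)benzaldehyde | O=Cc1c(O)cc(OCC=C(C)C)cc1O | intermediate
4 | 4-methoxyphenylglyoxal monohydrate (2,2-dihydroxy-1-(4-methoxyphenyl)ethan-1-one) | COc1ccc(cc1)C(=O)C(O)O | starting material
5 | 4-methoxyphenylglyoxal (2-(4-methoxyphenyl)-2-oxoacetaldehyde) | COc1ccc(cc1)C(=O)C=O | intermediate
6 | Breslow enaminol of 3 with 3-benzyl-5-(2-hydroxyethyl)-4-methylthiazol-2-ylidene (transient, alkene geometry not defined) | OC(=C1SC(CCO)=C(C)N1Cc1ccccc1)c1c(O)cc(OCC=C(C)C)cc1O | intermediate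
7 | 1-[2,6-dihydroxy-4-(3-methylbut-2-en-1-yloxy)phenyl]-2-hydroxy-3-(4-methoxyphenyl)propane-1,3-dione (racemic) | COc1ccc(cc1)C(=O)C(O)C(=O)c1c(O)cc(OCC=C(C)C)cc1O | intermediate
8 | 2,3,5-trihydroxy-2-(4-methoxyphenyl)-7-(3-methylbut-2-en-1-yloxy)chroman-4-one (hemiketal, mixture of racemic diastereomers) | COc1ccc(cc1)C1(O)Oc2cc(OCC=C(C)C)cc(O)c2C(=O)C1O | intermediate
9 | 3,5-dihydroxy-2-(4-methoxyphenyl)-7-(3-methylbut-2-en-1-yloxy)-4H-chromen-4-one (achiral) | COc1ccc(-c2oc3cc(OCC=C(C)C)cc(O)c3c(=O)c2O)cc1 | target

## Step count and risks

Total step count: 2. Longest linear sequence: 2 (1 → 3 → 9).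

The route has only two steps, so the three weakest points are the two stages of step 2 and then step 1.

**Risk 1 – step 2, C–C bond-forming stage.** Aldehyde 3 is 2,6-disubstituted and electron-rich, so 6 may form slowly. Glyoxal 5 can meanwhile self-condense, undergo carbene-mediated internal redox to a 4-methoxymandeloyl azolium, or hydroxyalkylate the phloroglucinol ring. The fallback makes the same C3–C4 bond with the same polarity but intramolecularly. It sets out from 3: one of the two equivalent ortho-hydroxyls is alkylated with methyl 2-bromo-2-(4-methoxyphenyl)acetate (COc1ccc(cc1)C(Br)C(=O)OC; K2CO3, DMF, 0 °C → rt) to give methyl 2-[2-formyl-3-hydroxy-5-(3-methylbut-2-en-1-yloxy)phenoxy]-2-(4-methoxyphenyl)acetate F1. A triazolium carbene (2-pentafluorophenyl-6,7-dihydro-5H-pyrrolo[2,1-c][1,2,4]triazolium tetrafluoroborate, DBU cat., toluene, 60 °C) then turns the formyl carbon into the acyl anion equivalent, which acylates itself on the tethered ester with loss of methoxide. This gives 5-hydroxy-2-(4-methoxyphenyl)-7-(3-methylbut-2-en-1-yloxy)chromane-3,4-dione F2, which enolises in the flask and so comes back to the route at 9. The ester acceptor is itself an extension of known chemistry; the closest analogues are carbene-catalysed aldehyde–ketone and aldehyde–nitrile cyclisations on the same aryloxymethyl tether.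

**Risk 2 – step 2, ring-closure and dehydration stage.** Diketone 7 can cleave by retro-Claisen reaction or oxidise in air before it closes, and the acid that completes the dehydration of 8 can cleave or cyclise the aryl prenyl ether. The fallback changes the order so that the acid-labile group is absent during the cascade. It sets out from 1 and 4: the same carbene-catalysed crossed benzoin is run on 1 and finished with AcOH/cat. H2SO4 at 80 °C to give kaempferide F3. F3 is then alkylated with 2 (1.0 equiv; K2CO3 1.0 equiv, acetone, rt) at the 7-OH, the most acidic phenol of a 3,5,7-trihydroxyflavone (5-OH is chelated, 3-OH is less acidic), and so comes back to the route at 9. The free 4-OH of 1 makes Breslow formation harder than with 3, so this fallback trades ether stability for a less reactive donor.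

**Risk 3 – step 1.** The phenoxide of 1 is ambident, so C-prenylation at C3/C5 and double O-alkylation lower the yield. The fallback replaces phenoxide alkylation by a Mitsunobu etherification. It sets out from 1: 3-methylbut-2-en-1-ol (CC(C)=CCO), PPh3 and DIAD in THF at 0 °C → rt react at the most acidic, non-chelated 4-OH without forming a free phenoxide, which suppresses C-alkylation, and it comes back to the route at 3. No new compound is made (F0).

## Further compounds

F1 | step 2 | methyl 2-[2-formyl-3-hydroxy-5-(3-methylbut-2-en-1-yloxy)phenoxy]-2-(4-methoxyphenyl)acetate (racemic) | COC(=O)C(Oc1cc(OCC=C(C)C)cc(O)c1C=O)c1ccc(OC)cc1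
F2 | step 2 | 5-hydroxy-2-(4-methoxyphenyl)-7-(3-methylbut-2-en-1-yloxy)chromane-3,4-dione (racemic, not isolated) | COc1ccc(cc1)C1Oc2cc(OCC=C(C)C)cc(O)c2C(=O)C1=O
F3 | step 2 | kaempferide (3,5,7-trihydroxy-2-(4-methoxyphenyl)-4H-chromen-4-one) | COc1ccc(cc1)-c1oc2cc(O)cc(O)c2c(=O)c1O
F0 | step 1 | none | none
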